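**Plan**

- Retrosynthesis: the aryl–C(=O) bond of the chalcone is cut first (ring lithiation plus a p-coumaroyl Weinreb amide). The side chain is traced back through an allylic transposition to an epoxy alcohol, and the two oxirane C–O bonds are cut to an (E)-allylic alcohol. Its C2=C3 alkene (Horner–Wadsworth–Emmons) and the aryl–CH2CH2 bond (aryl-lithium plus ethylene oxide) lead back to resorcinol.
- Enabling feature: in ArCH2–CH(OH)–C(=CH2)–CH2CH2CH=CMe2 the carbinol carbon lies between the benzylic CH2 and an exo-methylene carbon. This is the 1,3-transposed form of the primary allylic alcohol ArCH2–CH=C(R)–CH2OH, so the carbinol C–O bond can be made as one C–O bond of an oxirane ring.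
- Forward order: resorcinol bis-MOM ether, hydroxyethylation at C2, oxidation to the aldehyde, E-olefination with the homoprenylated phosphonoacetate, reduction. The oxirane (the only ring made) is then closed on this chain and reopened reductively (iodide, zinc) to the methylene carbinol.
- Endgame: silylation, OMOM-directed lithiation at C4, acylation with the MOM-protected p-coumaroyl Weinreb amide, acid removal of all protecting groups.
- Stereochemistry: the single stereocentre (R) is set by the D-(−)-tartrate ligand in the epoxidation and keeps its C–O bond to the end. The enone E geometry is that of 4-hydroxycinnamic acid.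

Key step: step 7

**Route**

Step 1
Reactants: 1 resorcinol
Product: 2 1,3-bis(methoxymethoxy)benzene
Conditions: NaH, MOMCl, DMF, 0 °C → rt
Reagents that add atoms: chloromethyl methyl ether, COCCl
Why: Williamson O-alkylation of the bis-phenoxide with the reactive α-chloro ether gives the bis-acetal, which later serves as the ortho-directing group.

Step 2
Reactants: 2 1,3-bis(methoxymethoxy)benzene
Product: 4 2-[2,6-bis(methoxymethoxy)phenyl]ethan-1-ol, via [2,6-bis(methoxymethoxy)phenyl]lithium 3 (not isolated)
Conditions: n-BuLi, THF, 0 °C → rt; ethylene oxide, −20 °C → rt; H2O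
Reagents that add atoms: ethylene oxide, C1CO1
Why: Directed ortho-metalation takes place at C2, the position flanked by both coordinating OMOM groups, and the aryl-lithium opens the epoxide by SN2 attack to add the hydroxyethyl arm.

Step 3
Reactants: 4 2-[2,6-bis(methoxymethoxy)phenyl]ethan-1-ol
Product: 5 2-[2,6-bis(methoxymethoxy)phenyl]acetaldehyde
Conditions: Dess–Martin periodinane, CH2Cl2, 0 °C → rt
Reagents that add atoms: none
Why: Dess–Martin oxidation stops at the aldehyde under near-neutral conditions that an enolisable arylacetaldehyde and the aryl acetals tolerate, and the product is used at once.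

Step 4
Reactants: 6 triethyl phosphonoacetate; 7 5-bromo-2-methylpent-2-ene
Product: 8 ethyl 2-(diethoxyphosphoryl)-6-methylhept-5-enoate (racemic)
Conditions: NaH, DME, 0 °C; then 7, NaI (cat.), 70 °C
Reagents that add atoms: none
Why: SN2 C-alkylation of the sodium phosphonoacetate enolate with the primary homoallylic bromide installs the homoprenyl branch, and an excess of the phosphonate keeps dialkylation low.

Step 5
Reactants: 5 2-[2,6-bis(methoxymethoxy)phenyl]acetaldehyde; 8 ethyl 2-(diethoxyphosphoryl)-6-methylhept-5-enoate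
Product: 9 ethyl (2E)-4-[2,6-bis(methoxymethoxy)phenyl]-2-(4-methylpent-3-en-1-yl)but-2-enoate
Conditions: LiCl, DBU, MeCN, 0 °C → rt
Reagents that add atoms: none
Why: Horner–Wadsworth–Emmons olefination of an α-alkyl phosphonoacetate under Masamune–Roush conditions should place the ester trans to the CH2Ar group (E) while the mild amine base limits enolisation of the aldehyde, and any Z isomer is removed by chromatography here or after step 6.

Step 6
Reactants: 9 ethyl (2E)-4-[2,6-bis(methoxymethoxy)phenyl]-2-(4-methylpent-3-en-1-yl)but-2-enoate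
Product: 10 (2E)-4-[2,6-bis(methoxymethoxy)phenyl]-2-(4-methylpent-3-en-1-yl)but-2-en-1-ol
Conditions: DIBAL-H, CH2Cl2, −78 → 0 °C; Rochelle salt
Reagents that add atoms: none
Why: 1,2-Reduction of the conjugated ester by DIBAL-H gives the primary allylic alcohol without change of alkene geometry and without touching the acetals.

Step 7
Reactants: 10 (2E)-4-[2,6-bis(methoxymethoxy)phenyl]-2-(4-methylpent-3-en-1-yl)but-2-en-1-ol
Product: 11 [(2R,3R)-3-{[2,6-bis(methoxymethoxy)phenyl]methyl}-2-(4-methylpent-3-en-1-yl)oxiran-2-yl]methanol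
Conditions: Ti(OiPr)4 (10 mol %), D-(−)-diisopropyl tartrate (12 mol %), t-BuOOH (anhydrous, decane), 4 Å MS, CH2Cl2, −20 °C
Reagents that add atoms: tert-butyl hydroperoxide, CC(C)(C)OO
Why: The allylic alcohol and t-BuOOH exchange onto titanium in the dimeric titanium–tartrate complex, and the distal peroxide oxygen is passed to the bound alkene in one concerted, stereospecific syn step; this is the Katsuki–Sharpless asymmetric epoxidation of an (E)-2,3-disubstituted allylic alcohol, the class of the (E)-2-methyl-3-alkylprop-2-en-1-ols. The oxirane thus closes by a [2+1] oxygen-atom transfer that forms both C–O bonds at once on one alkene face, not by cyclisation of an open-chain intermediate. C2 and C3 are set together by the tartrate ligand (reagent control): since the L-(+)-ester gives (2S,3S)-epoxides with this substrate class, the D-(−)-ester should give the (2R,3R)-epoxide, and the trans relation of CH2OH and CH2Ar follows from the E geometry. The step needs enantioface selectivity and chemoselectivity for the allylic alkene over the distal trisubstituted alkene and the electron-rich ring. Both come from the hydroxyl group, which anchors the substrate to titanium, whereas the remote alkene has no ligating group and should be inert to Ti/t-BuOOH at −20 °C. Molecular sieves allow catalytic titanium and limit Lewis-acid opening of the trisubstituted epoxide.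

Step 8
Reactants: 11 [(2R,3R)-3-{[2,6-bis(methoxymethoxy)phenyl]methyl}-2-(4-methylpent-3-en-1-yl)oxiran-2-yl]methanol
Product: 12 (2S,3R)-3-{[2,6-bis(methoxymethoxy)phenyl]methyl}-2-(iodomethyl)-2-(4-methylpent-3-en-1-yl)oxirane
Conditions: PPh3, I2, imidazole, CH2Cl2, 0 °C
Reagents that add atoms: iodine, II
Why: Appel-type iodination displaces the alkoxyphosphonium group at the primary carbon by SN2 and leaves the oxirane and both stereocentres intact, the C2 descriptor changing to S only because CH2I outranks the ring carbon.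

Step 9
Reactants: 12 (2S,3R)-3-{[2,6-bis(methoxymethoxy)phenyl]methyl}-2-(iodomethyl)-2-(4-methylpent-3-en-1-yl)oxirane
Product: 13 (2R)-1-[2,6-bis(methoxymethoxy)phenyl]-7-methyl-3-methylideneoct-6-en-2-ol
Conditions: Zn dust, EtOH, reflux; aq. NH4Cl
Reagents that add atoms: none
Why: Zinc reduces the C–I bond with loss of the β-oxygen (reductive opening of a 2,3-epoxy iodide, a Boord-type elimination), which cleaves the quaternary C2–O bond, creates the C=CH2 group and leaves the C3–O bond and hence the R carbinol configuration untouched.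

Step 10
Reactants: 13 (2R)-1-[2,6-bis(methoxymethoxy)phenyl]-7-methyl-3-methylideneoct-6-en-2-ol
Product: 14 tert-butyl({(2R)-1-[2,6-bis(methoxymethoxy)phenyl]-7-methyl-3-methylideneoct-6-en-2-yl}oxy)dimethylsilane
Conditions: TBSCl, imidazole, DMF, rt → 40 °C
Reagents that add atoms: tert-butyldimethylsilyl chloride, CC(C)(C)[Si](C)(C)Cl
Why: Silylation of the secondary alcohol removes the only acidic proton before the organolithium step and gives an ether that is stable to alkyl-lithium bases.

Step 11
Reactants: 15 (E)-4-hydroxycinnamic acid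
Product: 16 (2E)-3-(4-hydroxyphenyl)-N-methoxy-N-methylprop-2-enamide
Conditions: MeNH(OMe)·HCl, EDC·HCl, HOBt, Et3N, DMF, 0 °C → rt
Reagents that add atoms: N,O-dimethylhydroxylamine hydrochloride, CNOC.Cl
Why: Carbodiimide amide coupling through the HOBt active ester gives the Weinreb amide, the amine being far more nucleophilic than the phenol, and the E alkene is not affected.

Step 12
Reactants: 16 (2E)-3-(4-hydroxyphenyl)-N-methoxy-N-methylprop-2-enamide
Product: 17 (2E)-N-methoxy-3-[4-(methoxymethoxy)phenyl]-N-methylprop-2-enamide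
Conditions: NaH, MOMCl, THF, 0 °C → rt
Reagents that add atoms: chloromethyl methyl ether, COCCl
Why: Williamson alkylation of the phenoxide masks the acidic phenol so that it cannot quench the aryl-lithium in the next step.

Step 13
Reactants: 14 tert-butyl({(2R)-1-[2,6-bis(methoxymethoxy)phenyl]-7-methyl-3-methylideneoct-6-en-2-yl}oxy)dimethylsilane; 17 (2E)-N-methoxy-3-[4-(methoxymethoxy)phenyl]-N-methylprop-2-enamide
Product: 19 (2E)-1-{3-[(2R)-2-{[tert-butyl(dimethyl)silyl]oxy}-7-methyl-3-methylideneoct-6-en-1-yl]-2,4-bis(methoxymethoxy)phenyl}-3-[4-(methoxymethoxy)phenyl]prop-2-en-1-one, via ring-lithiated silyl ether 18 (not isolated)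
Conditions: s-BuLi, TMEDA, THF, −78 → −40 °C; 17, −78 → 0 °C; H2O
Reagents that add atoms: none
Why: Directed ortho-metalation by OMOM at C4, the only free position next to an acetal and the known site for 2-alkylresorcinol bis-MOM ethers, is followed by 1,2-addition of the aryl-lithium to the Weinreb amide, which stops at the ketone stage (Weinreb ketone synthesis).

Step 14
Reactants: 19 (2E)-1-{3-[(2R)-2-{[tert-butyl(dimethyl)silyl]oxy}-7-methyl-3-methylideneoct-6-en-1-yl]-2,4-bis(methoxymethoxy)phenyl}-3-[4-(methoxymethoxy)phenyl]prop-2-en-1-one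
Product: 20 (2E)-1-{2,4-dihydroxy-3-[(2R)-2-hydroxy-7-methyl-3-methylideneoct-6-en-1-yl]phenyl}-3-(4-hydroxyphenyl)prop-2-en-1-one (CNP0307786.1)
Conditions: HCl (ca. 1 M), MeOH–H2O 9:1, rt → 40 °C
Reagents that add atoms: none
Why: Acid-catalysed acetal exchange with methanol removes the three MOM groups and solvolyses the silyl ether in one operation, and dilute acid near room temperature is chosen so that the allylic alcohol, the two alkenes and the 2′-hydroxychalcone are not ionised or cyclised.

**Compound list**

1 | resorcinol | Oc1cccc(O)c1 | starting material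
2 | 1,3-bis(methoxymethoxy)benzene | COCOc1cccc(OCOC)c1 | intermediate
3 | [2,6-bis(methoxymethoxy)phenyl]lithium | [Li]c1c(OCOC)cccc1OCOC | intermediate (not isolated)
4 | 2-[2,6-bis(methoxymethoxy)phenyl]ethan-1-ol | OCCc1c(OCOC)cccc1OCOC | intermediate
5 | 2-[2,6-bis(methoxymethoxy)phenyl]acetaldehyde | O=CCc1c(OCOC)cccc1OCOC | intermediate
6 | triethyl phosphonoacetate | CCOC(=O)CP(=O)(OCC)OCC | starting material
7 | 5-bromo-2-methylpent-2-ene | CC(C)=CCCBr | starting material
8 | ethyl 2-(diethoxyphosphoryl)-6-methylhept-5-enoate (racemic) | CCOC(=O)C(CCC=C(C)C)P(=O)(OCC)OCC | intermediate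
9 | ethyl (2E)-4-[2,6-bis(methoxymethoxy)phenyl]-2-(4-methylpent-3-en-1-yl)but-2-enoate | CCOC(=O)/C(CCC=C(C)C)=C/Cc1c(OCOC)cccc1OCOC | intermediate
10 | (2E)-4-[2,6-bis(methoxymethoxy)phenyl]-2-(4-methylpent-3-en-1-yl)but-2-en-1-ol | OC/C(CCC=C(C)C)=C/Cc1c(OCOC)cccc1OCOC | intermediate
11 | [(2R,3R)-3-{[2,6-bis(methoxymethoxy)phenyl]methyl}-2-(4-methylpent-3-en-1-yl)oxiran-2-yl]methanol | OC[C@@]1(CCC=C(C)C)O[C@@H]1Cc1c(OCOC)cccc1OCOC | intermediate
12 | (2S,3R)-3-{[2,6-bis(methoxymethoxy)phenyl]methyl}-2-(iodomethyl)-2-(4-methylpent-3-en-1-yl)oxirane | IC[C@@]1(CCC=C(C)C)O[C@@H]1Cc1c(OCOC)cccc1OCOC | intermediate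
13 | (2R)-1-[2,6-bis(methoxymethoxy)phenyl]-7-methyl-3-methylideneoct-6-en-2-ol | C=C(CCC=C(C)C)[C@H](O)Cc1c(OCOC)cccc1OCOC | intermediate
14 | tert-butyl({(2R)-1-[2,6-bis(methoxymethoxy)phenyl]-7-methyl-3-methylideneoct-6-en-2-yl}oxy)dimethylsilane | C=C(CCC=C(C)C)[C@H](O[Si](C)(C)C(C)(C)C)Cc1c(OCOC)cccc1OCOC | intermediate
15 | (E)-4-hydroxycinnamic acid | O=C(O)/C=C/c1ccc(O)cc1 | starting material
16 | (2E)-3-(4-hydroxyphenyl)-N-methoxy-N-methylprop-2-enamide | CON(C)C(=O)/C=C/c1ccc(O)cc1 | intermediate
17 | (2E)-N-methoxy-3-[4-(methoxymethoxy)phenyl]-N-methylprop-2-enamide | CON(C)C(=O)/C=C/c1ccc(OCOC)cc1 | intermediate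
18 | {3-[(2R)-2-{[tert-butyl(dimethyl)silyl]oxy}-7-methyl-3-methylideneoct-6-en-1-yl]-2,4-bis(methoxymethoxy)phenyl}lithium | C=C(CCC=C(C)C)[C@H](O[Si](C)(C)C(C)(C)C)Cc1c(OCOC)ccc([Li])c1OCOC | intermediate (not isolated)
19 | (2E)-1-{3-[(2R)-2-{[tert-butyl(dimethyl)silyl]oxy}-7-methyl-3-methylideneoct-6-en-1-yl]-2,4-bis(methoxymethoxy)phenyl}-3-[4-(methoxymethoxy)phenyl]prop-2-en-1-one | C=C(CCC=C(C)C)[C@H](O[Si](C)(C)C(C)(C)C)Cc1c(OCOC)ccc(C(=O)/C=C/c2ccc(OCOC)cc2)c1OCOC | intermediate
20 | (2E)-1-{2,4-dihydroxy-3-[(2R)-2-hydroxy-7-methyl-3-methylideneoct-6-en-1-yl]phenyl}-3-(4-hydroxyphenyl)prop-2-en-1-one | C=C(CCC=C(C)C)[C@H](O)Cc1c(O)ccc(C(=O)/C=C/c2ccc(O)cc2)c1O | target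

**Step count and risks**

Total step count: 14. Longest linear sequence: 11 steps (1, 2, 3, 5, 6, 7, 8, 9, 10, 13, 14, from resorcinol). Step 4 and steps 11–12 are side branches.

Steps most likely to fail:

Step 5. Geometric control may be incomplete, and the base may move the new double bond into conjugation with the electron-rich ring or cause self-condensation of the enolisable aldehyde. Any Z-alcohol carried into step 7 would give the S carbinol, so geometric purity here equals enantiomeric purity later. The fallback sets out from 2 and 7 and comes back to the route at 10; it builds the trisubstituted alkene stereospecifically instead of by olefination. Purchased 4-{[tert-butyl(dimethyl)silyl]oxy}but-2-yn-1-ol (OCC#CCO[Si](C)(C)C(C)(C)C) is treated with Red-Al and then iodine (trans-hydroalumination, iodinolysis) to give (Z)-4-{[tert-butyl(dimethyl)silyl]oxy}-3-iodobut-2-en-1-ol F1. Bromide 7 is converted with zinc dust and LiCl in THF into bromo(4-methylpent-3-en-1-yl)zinc F2. Negishi coupling of F1 with an excess of F2 (Pd(dppf)Cl2, THF, 50 °C) should proceed with retention to (E)-3-({[tert-butyl(dimethyl)silyl]oxy}methyl)-7-methylocta-2,6-dien-1-ol F3. Appel bromination (CBr4, PPh3, CH2Cl2, 0 °C) gives {[(2E)-2-(2-bromoethylidene)-6-methylhept-5-en-1-yl]oxy}(tert-butyl)dimethylsilane F4. The lithio species 3, made from 2 as in step 2, is alkylated by F4 at the primary carbon (CuI cat., THF, −78 → 0 °C) to give tert-butyl({(2E)-4-[2,6-bis(methoxymethoxy)phenyl]-2-(4-methylpent-3-en-1-yl)but-2-en-1-yl}oxy)dimethylsilane F5, and TBAF in THF releases 10.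

Step 13. The hindered, doubly ortho-substituted aryl-lithium may add to the cinnamoyl amide at the β-carbon, or may be quenched by proton transfer before acylation. The fallback sets out from 14 and comes back at 19; it forms the enone by condensation instead of by acyl transfer. The aryl-lithium 18, generated as in step 13, is acetylated with N-methoxy-N-methylacetamide to give 1-{3-[(2R)-2-{[tert-butyl(dimethyl)silyl]oxy}-7-methyl-3-methylideneoct-6-en-1-yl]-2,4-bis(methoxymethoxy)phenyl}ethan-1-one F6. Claisen–Schmidt condensation of F6 with purchased 4-(methoxymethoxy)benzaldehyde (COCOc1ccc(C=O)cc1; Ba(OH)2·8H2O, MeOH, 40 °C) should then give the (E)-chalcone 19 by aldol addition and dehydration.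

Step 14. Protic acid may ionise the allylic alcohol, add the freed ortho-phenols across the side-chain alkenes (chroman formation), add methanol to the trisubstituted alkene, or close the 2′-hydroxychalcone to the flavanone. The fallback sets out from 19 and comes back at 20; it unmasks in two stages without protic acid. Buffered fluoride (TBAF, AcOH, THF, rt) removes the silyl group to give (2E)-1-{3-[(2R)-2-hydroxy-7-methyl-3-methylideneoct-6-en-1-yl]-2,4-bis(methoxymethoxy)phenyl}-3-[4-(methoxymethoxy)phenyl]prop-2-en-1-one F7. TMSOTf with 2,2′-bipyridyl (CH2Cl2, 0 °C) then exchanges the three aryl MOM acetals for trimethylsilyl ethers by silyl transfer, silylating the free alcohol as well, to give (2E)-1-{3-[(2R)-7-methyl-3-methylidene-2-[(trimethylsilyl)oxy]oct-6-en-1-yl]-2,4-bis[(trimethylsilyl)oxy]phenyl}-3-{4-[(trimethylsilyl)oxy]phenyl}prop-2-en-1-one F8. F8 is hydrolysed to 20 on work-up with water and dilute citric acid.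

**Further compounds**

F1 | step 5 | (Z)-4-{[tert-butyl(dimethyl)silyl]oxy}-3-iodobut-2-en-1-ol | OC/C=C(\I)CO[Si](C)(C)C(C)(C)C
F2 | step 5 | bromo(4-methylpent-3-en-1-yl)zinc | CC(C)=CCC[Zn]Br
F3 | step 5 | (E)-3-({[tert-butyl(dimethyl)silyl]oxy}methyl)-7-methylocta-2,6-dien-1-ol | OC/C=C(\CCC=C(C)C)CO[Si](C)(C)C(C)(C)C
F4 | step 5 | {[(2E)-2-(2-bromoethylidene)-6-methylhept-5-en-1-yl]oxy}(tert-butyl)dimethylsilane | BrC/C=C(\CCC=C(C)C)CO[Si](C)(C)C(C)(C)C
F5 | step 5 | tert-butyl({(2E)-4-[2,6-bis(methoxymethoxy)phenyl]-2-(4-methylpent-3-en-1-yl)but-2-en-1-yl}oxy)dimethylsilane | CC(C)(C)[Si](C)(C)OC/C(CCC=C(C)C)=C/Cc1c(OCOC)cccc1OCOC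
F6 | step 13 | 1-{3-[(2R)-2-{[tert-butyl(dimethyl)silyl]oxy}-7-methyl-3-methylideneoct-6-en-1-yl]-2,4-bis(methoxymethoxy)phenyl}ethan-1-one | C=C(CCC=C(C)C)[C@H](O[Si](C)(C)C(C)(C)C)Cc1c(OCOC)ccc(C(C)=O)c1OCOC
F7 | step 14 | (2E)-1-{3-[(2R)-2-hydroxy-7-methyl-3-methylideneoct-6-en-1-yl]-2,4-bis(methoxymethoxy)phenyl}-3-[4-(methoxymethoxy)phenyl]prop-2-en-1-one | C=C(CCC=C(C)C)[C@H](O)Cc1c(OCOC)ccc(C(=O)/C=C/c2ccc(OCOC)cc2)c1OCOC
F8 | step 14 | (2E)-1-{3-[(2R)-7-methyl-3-methylidene-2-[(trimethylsilyl)oxy]oct-6-en-1-yl]-2,4-bis[(trimethylsilyl)oxy]phenyl}-3-{4-[(trimethylsilyl)oxy]phenyl}prop-2-en-1-one | C=C(CCC=C(C)C)[C@H](O[Si](C)(C)C)Cc1c(O[Si](C)(C)C)ccc(C(=O)/C=C/c2ccc(O[Si](C)(C)C)cc2)c1O[Si](C)(C)C
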